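## Structural features

The target is a linear C15 chain folded into one tetrahydropyran: the ring oxygen joins C6 and C10, and the ring carries in turn the (Z)-pent-2-en-4-ynyl arm (C6), chlorine (C7), a methylene (C8), bromine (C9) and the (E)-3-bromopent-2-enyl arm (C10). The stereocentres stand in two adjacent pairs, C6/C7 and C9/C10, and all four substituents lie on one face of the ring (6S,7S,9R,10R). With both carbon arms equatorial the two halogens are therefore 1,3-diaxial. Fragile groups are the terminal (Z)-enyne, the trisubstituted (E)-vinyl bromide, and the two secondary halides, each with antiperiplanar hydrogens ready for elimination. The real difficulty is threefold: the 2,6-cis relation across the ether oxygen, two axial carbon–halogen bonds that must come from equatorial alcohols by clean inversion, and the near mirror symmetry of the ring, which makes the C7 and C9 oxygens hard to tell apart. The key step exploits the fact that C9 and C10 lie across the ring oxygen from C6. A glycolate unit (C10–C11) on the C6 oxygen, esterified to a C7 hydroxyl, forms a 1,4-dioxan-2-one. A [3,3] shift of its ketene acetal passes the C6 chirality through C7 onto C10 and C9 and leaves the C7=C8 alkene and the C11 carboxyl as handles.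

## Logic of the disconnections

41 ⇒ 40 ⇒ 38. Bonds cut: C1–Si and C7–Cl. The alkyne stays silylated to the end and chlorine enters last, from the equatorial C7 alcohol of opposite configuration. The gain is that the finished dihalide meets only one further reagent. The demand is clean inversion at C7 past the axial C9 bromine and a desilylation that eliminates neither halide.

38 ⇒ 35 + 36. Bond cut: C3=C4. This separates the three-carbon enyne terminus 36 from a C4 aldehyde stored as lactol 35, so C1–C3 arrive in one step with the alkene geometry. The forward step must be Z-selective on a lactol and must tolerate an axial secondary bromide.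

35 ⇒ 34 ⇒ 32 ⇒ 30. Bonds cut: C9–Br and the acyl–O7 bond of the lactone. The C7 and C9 hydroxyls of 30 are nearly equivalent, but only O7 can reach an oxidised C4. The γ-lactone therefore labels O7, frees O9 for bromination and brings C4 to the carbonyl level without protecting-group steps. The demands are an oxidant that spares secondary alcohols and an invertive bromination at C9.

30 ⇒ 29 ⇒ 26. Bond cut: C7–O. The C7=C8 alkene of 26 is flanked by two oxygenated carbons, so an external reagent cannot choose between C7 and C8. A silicon tether on O9 can reach only C7 and only the face of O9. This derives the C7 stereocentre from C9, but the hydrosilylation must close a bridged siloxane (28) across a ring alkene.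

26 ⇒ 25 ⇒ 23 ⇒ 20 + 21. Bonds cut: C13–Br with C12–H, then C11–C12. The vinyl bromide is a syn H/Br adduct of alkyne 23, which comes from triflate 20 and the four-carbon alkyne 21. C12–C15 arrive in one C–C bond formation. Hydrozirconation must place the metal on C13, and it must come before the platinum step, which an alkyne would not survive.

20 ⇒ 19 ⇒ 18. No skeletal bond is cut; the C11 carboxyl is the precursor of the C11 leaving group. The C9 ether must survive hydride and triflation.

18 ⇒ 15. Bond formed in the forward sense: C9–C10; bond broken: O–C7. The whole ring with C9 and C10 is traced to a dioxanone in which only C6 and C7 are stereogenic. The forward step needs a trans-5,6-disubstituted dioxanone and a pure Z enol ether.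

15 ⇒ 14 ⇒ 10 + 4. The Z alkene comes from an alkyne. Then the C7–C8 bond and the lactone C11–O bond are cut, giving aldehyde 10 and an alkoxyacetylide made from 4. The addition must be chelation-controlled (syn), and the acid-labile ynol and enol ethers must be handled under buffered conditions.

10 ⇒ 9 ⇒ 7 + 8; 7 ⇒ 6 ⇒ 5; 4 ⇒ 1 + 2. The ether bond O–C10 is cut to 8. The C7 carbonyl is carried as an amide so that it can be reduced beside the glycolate ester. The stereocentre comes from 5, and the acetylide precursor 4 from 1 and 2.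

## Other disconnections considered

Alternative 1: The cut is at C5–C6 and C10–C11, the two ring-to-arm bonds. In the forward step an amine base would convert 6-acetoxy-2H-pyran-3(6H)-one A1 into a 3-oxidopyrylium ylide, which would add 2,2-dimethyl-1,3-dioxole A2 in a [5+2] sense to give bicycle A3. Later cleavage of the two-carbon diol bridge would leave cis formyl stubs on C6 and C10.
- In its favour: the 2,6-cis relation is fixed by the bicycle. The enone of A3 has a carbonyl at one end of C7–C9 and a conjugate position at the other, so the two future halogen sites are chemically distinct from the start. On this point it is better than the chosen plan, which needs a lactone detour. It also reaches the ring in fewer steps.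
- Against it here: the parent cycloaddition sets no absolute configuration, whereas the chosen plan takes it from 5. After bridge cleavage the two formyl groups are almost equivalent, and all eight arm carbons (C1–C4 and C12–C15) remain to be added. A2 is volatile and must be prepared.
- Comparison: equal on 2,6-cis control (geometric in both), better on C7/C9 differentiation, worse on absolute stereocontrol and arm construction. No saving in steps is expected overall.

Alternative 2: The cut is at C6–C7. Samarium diiodide A6 (divalent samarium) would reduce the aldehyde of acrylate A5 to a ketyl, which adds to the β-carbon of the alkoxyacrylate and closes oxane A7. C9 and C10 would come from C3 and C4 of 2-deoxy-D-ribose A4.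
- In its favour: this ketyl–olefin closure is a well-precedented route to 2,6-cis-2,3-trans oxanes. A7 has the C7 hydroxyl free and the C9 oxygen silylated, so the differentiation that costs the chosen plan three steps comes for nothing. The C12–C15 alkyne and a C4 ester are already in place. On these points it is better than the chosen plan, and it is probably shorter.
- Against it here: more than two equivalents of an air-sensitive lanthanide reductant are needed. The three hydroxyls of A4 must be manipulated selectively to reach A5. A5 is an aldehyde with a β-silyloxy group and is prone to elimination.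
- Comparison: both plans fix the ring geometry in the ring-forming step. The chosen plan creates C9 and C10 together from one remote centre in a closed-shell concerted step; alternative 2 buys them and creates C6/C7 by single-electron chemistry. On step economy and hydroxyl differentiation alternative 2 is the stronger plan.

Alternative 3: The cut is at O–C10, with the ring carbons drawn from a furan. N-Bromosuccinimide A9 in aqueous THF would oxidise furyl carbinol A8, and the carbinol oxygen would close on the unveiled C10 carbonyl to give pyranone A10 (Achmatowicz ring expansion).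
- In its favour: it is short and scalable. The single carbinol centre is accessible by asymmetric ketone reduction. C11–C15 are already on the furan. A10 has C7 as a carbonyl and C9 as the enone β-carbon, so the two sites are differentiated. On step count and differentiation it is better than the chosen plan.
- Against it here: C10 would rest on an ionic hydride reduction of the hemiketal, C9 on a conjugate addition and C7 on a ketone reduction: three separate diastereoselective steps. The C6 centre stays α to a ketone and epimerisable until late. The alkyne must survive electrophilic bromine.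
- Comparison: equal on the final all-equatorial diol pattern and on 2,6-cis control. The chosen plan is more certain for C9/C10, which are set together with no epimerisable centre, but it is longer.

Key step: step 8

Assumptions (remarks on the chemistry):
- (S)-3-Hydroxyoxolan-2-one 5, the commercial lactone of C4-reduced L-malic acid, is taken as the chiral starting material.
- The enol ether oxygen carries a 4-methoxybenzyl (PMB) group and C4 a tert-butyldimethylsilyl (TBS) ether, so that the C9 oxygen can be freed oxidatively without touching silicon.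
- TIPS = triisopropylsilyl.

## Steps

Step 1
Reactants: 1 4-methoxybenzyl alcohol; 2 trichloroethylene
Product: 4 1-{[(E)-1,2-dichloroethenyl]oxymethyl}-4-methoxybenzene, via dichloroacetylene 3 (not isolated)
Conditions: KN(SiMe3)2 (1.05 equiv), THF, 0 °C; then 2, −40 °C → rt, N2
Reagents that add atoms: none
Why: Base-induced loss of HCl from 2 gives 3, to which the potassium alkoxide adds in an anti sense to give the (E)-dichlorovinyl ether (Greene-type ynol ether precursor synthesis). The toxic, explosive alkyne 3 stays dilute and is consumed as it forms, and an amide base replaces potassium hydride.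

Step 2
Reactants: 5 (S)-3-hydroxyoxolan-2-one
Product: 6 (2S)-2,4-dihydroxy-N-methoxy-N-methylbutanamide
Conditions: MeNH(OMe)·HCl (1.6 equiv), i-PrMgCl (3.3 equiv), THF, −20 → 0 °C
Reagents that add atoms: N,O-dimethylhydroxylamine hydrochloride, CNOC.Cl
Why: Lactone aminolysis by the chloromagnesium amide (Weinreb amide formation); the stereocentre is not touched.

Step 3
Reactants: 6 (2S)-2,4-dihydroxy-N-methoxy-N-methylbutanamide
Product: 7 (2S)-4-(tert-butyldimethylsilyloxy)-2-hydroxy-N-methoxy-N-methylbutanamide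
Conditions: TBSCl (1.05 equiv), imidazole, CH2Cl2, 0 °C
Reagents that add atoms: tert-butyldimethylsilyl chloride, CC(C)(C)[Si](C)(C)Cl
Why: Selective silylation of the primary hydroxyl, which also stops relactonisation.

Step 4
Reactants: 7 (2S)-4-(tert-butyldimethylsilyloxy)-2-hydroxy-N-methoxy-N-methylbutanamide; 8 methyl bromoacetate
Product: 9 methyl 2-{[(2S)-4-(tert-butyldimethylsilyloxy)-1-[methoxy(methyl)amino]-1-oxobutan-2-yl]oxy}acetate
Conditions: NaH (1.1 equiv), Bu4NI (cat.), THF, 0 °C → rt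
Reagents that add atoms: none
Why: Williamson etherification puts C10–C11 on the C6 oxygen; the α-proton of an amide is less acidic than that of an ester, so the centre should not epimerise.

Step 5
Reactants: 9 methyl 2-{[(2S)-4-(tert-butyldimethylsilyloxy)-1-[methoxy(methyl)amino]-1-oxobutan-2-yl]oxy}acetate
Product: 10 methyl 2-{[(2S)-4-(tert-butyldimethylsilyloxy)-1-oxobutan-2-yl]oxy}acetate
Conditions: Cp2Zr(H)Cl (1.5 equiv), THF, rt, 20 min; used at once
Reagents that add atoms: none
Why: Hydrozirconation of the amide carbonyl and hydrolysis (Georg amide-to-aldehyde reduction) is chemoselective for tertiary amides over esters, so the glycolate ester should survive.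

Step 6
Reactants: 4 1-{[(E)-1,2-dichloroethenyl]oxymethyl}-4-methoxybenzene; 10 methyl 2-{[(2S)-4-(tert-butyldimethylsilyloxy)-1-oxobutan-2-yl]oxy}acetate
Product: 14 (5S,6S)-5-[2-(tert-butyldimethylsilyloxy)ethyl]-6-{[(4-methoxybenzyl)oxy]ethynyl}-1,4-dioxan-2-one, via lithium acetylide 11 (not isolated), via alkynylzinc bromide 12 (not isolated), via zinc alkoxide 13 (not isolated)
Conditions: 4, n-BuLi (2.2 equiv), Et2O, −78 → −40 °C; ZnBr2, −40 → 0 °C; 10, −78 → 0 °C; then rt; NaHCO3 work-up, Et3N-washed silica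
Reagents that add atoms: none
Why: Elimination and Cl/Li exchange turn 4 into the alkoxyacetylide. Its zinc derivative should add under Cram-chelate control: zinc bridges the aldehyde and α-ether oxygens and the alkyne attacks anti to the C5 chain, giving the 6,7-syn adduct (3S,4S in 13). The alkoxide then closes on the methyl ester to the trans-dioxanone.

Step 7
Reactants: 14 (5S,6S)-5-[2-(tert-butyldimethylsilyloxy)ethyl]-6-{[(4-methoxybenzyl)oxy]ethynyl}-1,4-dioxan-2-one
Product: 15 (5S,6S)-5-[2-(tert-butyldimethylsilyloxy)ethyl]-6-{(Z)-2-[(4-methoxybenzyl)oxy]ethenyl}-1,4-dioxan-2-one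
Conditions: H2 (1 atm), Pd/CaCO3/Pb(OAc)2, quinoline, EtOAc, rt
Reagents that add atoms: none
Why: Syn semihydrogenation of the electron-rich ynol ether on poisoned palladium gives the Z enol ether; the benzylic ether and the lactone should be untouched at 1 atm.

Step 8
Reactants: 15 (5S,6S)-5-[2-(tert-butyldimethylsilyloxy)ethyl]-6-{(Z)-2-[(4-methoxybenzyl)oxy]ethenyl}-1,4-dioxan-2-one
Product: 18 (2S,3S,6S)-6-[2-(tert-butyldimethylsilyloxy)ethyl]-3-[(4-methoxybenzyl)oxy]-3,6-dihydro-2H-pyran-2-carboxylic acid, via silyl ketene acetal 16 (not isolated), via trimethylsilyl ester 17 (not isolated)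
Conditions: LiN(SiMe3)2 (1.3 equiv), Me3SiCl/Et3N, THF, −78 °C; then toluene, 80 °C; pH 5 buffer work-up
Reagents that add atoms: none
Why: Deprotonation at C10, the only α-position of the lactone, with in-situ silylation gives the endocyclic ketene acetal 16; its C10 terminus bonds to C9 of the enol ether while the allylic O–C7 bond breaks in a concerted suprafacial [3,3] shift (Ireland–Claisen rearrangement). The closest known reaction type is the ring contraction of 6-alkenyl-1,4-dioxan-2-one ketene acetals to cis-2,6-disubstituted dihydropyran-2-carboxylic acids. The dihydropyran (O, C6, C7=C8, C9, C10) closes by this C9–C10 bond formation inside a bicyclo[2.2.2]-like boat array, in which the O–C6 unit bridges the termini C10 and C7; formally the closure is endo at C9, but it is a pericyclic ring contraction and not a polar cyclisation. C10 is set by the tether: the bond can form only on the face that carries the axial C7 alkenyl arm, which is trans to the C6 side chain, so the C6 and C10 substituents end cis (2S in 18). C9 is set by alkene geometry: in the enforced boat the Z alkoxy group points to the side of the bridge and ends trans to the C11 carboxyl (3S in 18). The step needs a geometrically pure Z enol ether, O-silylation before any benzylic deprotonation, and rearrangement faster than loss of the ketene acetal; the hexamethyldisilazide base with internal quench and the donor-substituted alkene terminus should secure this. Ester 17 is hydrolysed on work-up.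

Step 9
Reactants: 18 (2S,3S,6S)-6-[2-(tert-butyldimethylsilyloxy)ethyl]-3-[(4-methoxybenzyl)oxy]-3,6-dihydro-2H-pyran-2-carboxylic acid
Product: 19 [(2R,3S,6S)-6-[2-(tert-butyldimethylsilyloxy)ethyl]-3-[(4-methoxybenzyl)oxy]-3,6-dihydro-2H-pyran-2-yl]methanol
Conditions: LiAlH4, THF, 0 °C → rt
Reagents that add atoms: none
Why: Hydride reduction of the acid to the C11 alcohol; ethers and the alkene are inert (the descriptor at C10 changes by priority only).

Step 10
Reactants: 19 [(2R,3S,6S)-6-[2-(tert-butyldimethylsilyloxy)ethyl]-3-[(4-methoxybenzyl)oxy]-3,6-dihydro-2H-pyran-2-yl]methanol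
Product: 20 [(2R,3S,6S)-6-[2-(tert-butyldimethylsilyloxy)ethyl]-3-[(4-methoxybenzyl)oxy]-3,6-dihydro-2H-pyran-2-yl]methyl trifluoromethanesulfonate
Conditions: Tf2O, 2,6-lutidine, CH2Cl2, −78 °C; cold work-up, used crude
Reagents that add atoms: trifluoromethanesulfonic anhydride, O=S(=O)(OS(=O)(=O)C(F)(F)F)C(F)(F)F
Why: Sulfonylation of the primary alcohol; a triflate is needed because the carbon is β-branched and β-oxygenated.

Step 11
Reactants: 20 [(2R,3S,6S)-6-[2-(tert-butyldimethylsilyloxy)ethyl]-3-[(4-methoxybenzyl)oxy]-3,6-dihydro-2H-pyran-2-yl]methyl trifluoromethanesulfonate; 21 but-1-yne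
Product: 23 (2R,3S,6S)-6-[2-(tert-butyldimethylsilyloxy)ethyl]-3-[(4-methoxybenzyl)oxy]-2-(pent-2-yn-1-yl)-3,6-dihydro-2H-pyran, via but-1-ynyllithium 22 (not isolated)
Conditions: 21, n-BuLi, THF, −78 °C; then 20, DMPU, −78 → −20 °C
Reagents that add atoms: none
Why: SN2 displacement of a primary triflate by a lithium acetylide forms C11–C12; DMPU replaces HMPA.

Step 12
Reactants: 23 (2R,3S,6S)-6-[2-(tert-butyldimethylsilyloxy)ethyl]-3-[(4-methoxybenzyl)oxy]-2-(pent-2-yn-1-yl)-3,6-dihydro-2H-pyran
Product: 25 (2R,3S,6S)-2-[(2E)-3-bromopent-2-en-1-yl]-6-[2-(tert-butyldimethylsilyloxy)ethyl]-3-[(4-methoxybenzyl)oxy]-3,6-dihydro-2H-pyran, via alkenylzirconocene 24 (not isolated)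
Conditions: Cp2Zr(H)Cl (1.5 equiv), THF, rt → 40 °C; then N-bromosuccinimide, 0 °C
Reagents that add atoms: N-bromosuccinimide, O=C1CCC(=O)N1Br
Why: Syn hydrozirconation, with a slight excess of hydride to equilibrate the alkenylmetal to the less hindered position (Zr on C13, away from the β-branched ring side), then bromination with retention gives the E bromide. The alkyne reacts far faster than the hindered ring alkene.

Step 13
Reactants: 25 (2R,3S,6S)-2-[(2E)-3-bromopent-2-en-1-yl]-6-[2-(tert-butyldimethylsilyloxy)ethyl]-3-[(4-methoxybenzyl)oxy]-3,6-dihydro-2H-pyran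
Product: 26 (2R,3S,6S)-2-[(2E)-3-bromopent-2-en-1-yl]-6-[2-(tert-butyldimethylsilyloxy)ethyl]-3,6-dihydro-2H-pyran-3-ol
Conditions: DDQ, CH2Cl2/pH 7 buffer, 0 °C
Reagents that add atoms: none
Why: Oxidative cleavage of the PMB ether; the silyl ether and the vinyl bromide are inert.

Step 14
Reactants: 26 (2R,3S,6S)-2-[(2E)-3-bromopent-2-en-1-yl]-6-[2-(tert-butyldimethylsilyloxy)ethyl]-3,6-dihydro-2H-pyran-3-ol
Product: 29 (2R,3S,5R,6S)-2-[(2E)-3-bromopent-2-en-1-yl]-6-[2-(tert-butyldimethylsilyloxy)ethyl]oxane-3,5-diol, via dimethylsilyl ether 27 (not isolated), via bicyclic siloxane 28 (not isolated)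
Conditions: (HMe2Si)2NH, rt, then vacuum; Pt2[(CH2=CHSiMe2)2O]3 (1 mol %, zerovalent platinum), toluene, 60 °C; then 30% H2O2, KF, KHCO3, THF/MeOH, rt
Reagents that add atoms: hydrogen peroxide, OO
Why: Platinum-catalysed intramolecular hydrosilylation of the allylic hydrosilyl ether can close only in the 5-endo sense, so silicon is delivered to C7 on the face of the C9 oxygen. Tamao oxidation with retention then gives the C7 hydroxyl cis to the C9 hydroxyl and trans to the C6 arm (5R).

Step 15
Reactants: 29 (2R,3S,5R,6S)-2-[(2E)-3-bromopent-2-en-1-yl]-6-[2-(tert-butyldimethylsilyloxy)ethyl]oxane-3,5-diol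
Product: 30 (2R,3S,5R,6S)-2-[(2E)-3-bromopent-2-en-1-yl]-6-(2-hydroxyethyl)oxane-3,5-diol
Conditions: camphorsulfonic acid (10 mol %), MeOH, 0 °C
Reagents that add atoms: none
Why: Acid-catalysed methanolysis of the primary silyl ether.

Step 16
Reactants: 30 (2R,3S,5R,6S)-2-[(2E)-3-bromopent-2-en-1-yl]-6-(2-hydroxyethyl)oxane-3,5-diol
Product: 32 (3aS,5R,6S,7aR)-5-[(2E)-3-bromopent-2-en-1-yl]-6-hydroxyhexahydro-2H-furo[3,2-b]pyran-2-one, via lactol 31 (not isolated)
Conditions: TEMPO (20 mol %), PhI(OAc)2 (2.5 equiv), CH2Cl2, rt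
Reagents that add atoms: none
Why: Oxoammonium oxidation is selective for the primary alcohol. The C4 aldehyde closes on the C7 hydroxyl, the only one within reach, and the lactol is oxidised on to the trans-fused γ-lactone, which marks O7 and leaves the C9 hydroxyl free.

Step 17
Reactants: 32 (3aS,5R,6S,7aR)-5-[(2E)-3-bromopent-2-en-1-yl]-6-hydroxyhexahydro-2H-furo[3,2-b]pyran-2-one
Product: 34 (3aS,5R,6R,7aR)-6-bromo-5-[(2E)-3-bromopent-2-en-1-yl]hexahydro-2H-furo[3,2-b]pyran-2-one, via triflate 33 (not isolated)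
Conditions: Tf2O, 2,6-lutidine, CH2Cl2, −40 °C; then Bu4NBr, −40 °C → rt
Reagents that add atoms: tetrabutylammonium bromide, CCCC[N+](CCCC)(CCCC)CCCC.[Br-]
Why: SN2 displacement of the equatorial triflate by bromide along the axial line gives the axial C9 bromide with inversion (as in carbohydrate triflate inversions). The equatorial leaving group has no antiperiplanar hydrogen, and the β-oxygen disfavours ionisation.

Step 18
Reactants: 34 (3aS,5R,6R,7aR)-6-bromo-5-[(2E)-3-bromopent-2-en-1-yl]hexahydro-2H-furo[3,2-b]pyran-2-one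
Product: 35 (3aS,5R,6R,7aR)-6-bromo-5-[(2E)-3-bromopent-2-en-1-yl]hexahydro-2H-furo[3,2-b]pyran-2-ol (anomeric mixture)
Conditions: i-Bu2AlH (1.1 equiv), CH2Cl2, −78 °C; potassium sodium tartrate work-up
Reagents that add atoms: none
Why: Partial reduction of the γ-lactone to the lactol, the masked C4 aldehyde; the halides are inert at −78 °C.

Step 19
Reactants: 35 (3aS,5R,6R,7aR)-6-bromo-5-[(2E)-3-bromopent-2-en-1-yl]hexahydro-2H-furo[3,2-b]pyran-2-ol; 36 1,3-bis(triisopropylsilyl)propyne
Product: 38 (2S,3R,5R,6R)-5-bromo-6-[(2E)-3-bromopent-2-en-1-yl]-2-[(2Z)-5-(triisopropylsilyl)pent-2-en-4-yn-1-yl]oxan-3-ol, via lithiated propyne 37 (not isolated)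
Conditions: 36 (3 equiv), n-BuLi, THF, −78 °C; then 35, −78 → 0 °C
Reagents that add atoms: none
Why: Peterson olefination: one equivalent of 37 deprotonates the lactol, the open hydroxy aldehyde adds a second, and syn elimination of the silanolate, steered by the bulky silyl groups, should give the Z enyne and free the C7 hydroxyl.

Step 20
Reactants: 38 (2S,3R,5R,6R)-5-bromo-6-[(2E)-3-bromopent-2-en-1-yl]-2-[(2Z)-5-(triisopropylsilyl)pent-2-en-4-yn-1-yl]oxan-3-ol
Product: 40 triisopropyl{(3Z)-5-[(2S,3S,5R,6R)-5-bromo-6-[(2E)-3-bromopent-2-en-1-yl]-3-chlorooxan-2-yl]pent-3-en-1-yn-1-yl}silane, via triflate 39 (not isolated)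
Conditions: Tf2O, 2,6-lutidine, CH2Cl2, −40 °C; then Bu4NCl, −40 °C → rt
Reagents that add atoms: tetrabutylammonium chloride, CCCC[N+](CCCC)(CCCC)CCCC.[Cl-]
Why: The same invertive triflate displacement at C7 puts chlorine axial, cis to bromine and to both arms. The smaller halide is brought in last because it must pass the axial C9 bromine.

Step 21
Reactants: 40 triisopropyl{(3Z)-5-[(2S,3S,5R,6R)-5-bromo-6-[(2E)-3-bromopent-2-en-1-yl]-3-chlorooxan-2-yl]pent-3-en-1-yn-1-yl}silane
Product: 41 (2R,3R,5S,6S)-3-bromo-2-[(2E)-3-bromopent-2-en-1-yl]-5-chloro-6-[(2Z)-pent-2-en-4-yn-1-yl]oxane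
Conditions: Bu4NF (1.1 equiv), THF, −20 → 0 °C
Reagents that add atoms: none
Why: Fluoride cleaves the C(sp)–Si bond; low temperature and a short reaction time should avoid E2 loss of the axial halides.

## Compound list

1 | 4-methoxybenzyl alcohol | COc1ccc(CO)cc1 | starting material
2 | trichloroethylene | ClC=C(Cl)Cl | starting material
3 | dichloroacetylene | ClC#CCl | intermediate (not isolated)
4 | 1-{[(E)-1,2-dichloroethenyl]oxymethyl}-4-methoxybenzene | Cl/C=C(/Cl)OCc1ccc(OC)cc1 | intermediate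
5 | (S)-3-hydroxyoxolan-2-one | O=C1OCC[C@@H]1O | starting material
6 | (2S)-2,4-dihydroxy-N-methoxy-N-methylbutanamide | CON(C)C(=O)[C@@H](O)CCO | intermediate
7 | (2S)-4-(tert-butyldimethylsilyloxy)-2-hydroxy-N-methoxy-N-methylbutanamide | CON(C)C(=O)[C@@H](O)CCO[Si](C)(C)C(C)(C)C | intermediate
8 | methyl bromoacetate | COC(=O)CBr | starting material
9 | methyl 2-{[(2S)-4-(tert-butyldimethylsilyloxy)-1-[methoxy(methyl)amino]-1-oxobutan-2-yl]oxy}acetate | CON(C)C(=O)[C@@H](OCC(=O)OC)CCO[Si](C)(C)C(C)(C)C | intermediate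
10 | methyl 2-{[(2S)-4-(tert-butyldimethylsilyloxy)-1-oxobutan-2-yl]oxy}acetate | O=C[C@@H](OCC(=O)OC)CCO[Si](C)(C)C(C)(C)C | intermediate
11 | lithium [(4-methoxybenzyl)oxy]acetylide | [Li]C#COCc1ccc(OC)cc1 | intermediate (not isolated)
12 | bromo{[(4-methoxybenzyl)oxy]ethynyl}zinc | Br[Zn]C#COCc1ccc(OC)cc1 | intermediate (not isolated)
13 | bromozinc alkoxide of methyl 2-{[(3S,4S)-1-(tert-butyldimethylsilyloxy)-4-hydroxy-6-[(4-methoxybenzyl)oxy]hex-5-yn-3-yl]oxy}acetate | COC(=O)CO[C@@H](CCO[Si](C)(C)C(C)(C)C)[C@@H](O[Zn]Br)C#COCc1ccc(OC)cc1 | intermediate (not isolated)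
14 | (5S,6S)-5-[2-(tert-butyldimethylsilyloxy)ethyl]-6-{[(4-methoxybenzyl)oxy]ethynyl}-1,4-dioxan-2-one | O=C1CO[C@@H](CCO[Si](C)(C)C(C)(C)C)[C@H](C#COCc2ccc(OC)cc2)O1 | intermediate
15 | (5S,6S)-5-[2-(tert-butyldimethylsilyloxy)ethyl]-6-{(Z)-2-[(4-methoxybenzyl)oxy]ethenyl}-1,4-dioxan-2-one | O=C1CO[C@@H](CCO[Si](C)(C)C(C)(C)C)[C@H](/C=C\OCc2ccc(OC)cc2)O1 | intermediate (key-step precursor)
16 | (2S,3S)-2-[2-(tert-butyldimethylsilyloxy)ethyl]-3-{(Z)-2-[(4-methoxybenzyl)oxy]ethenyl}-5-(trimethylsilyloxy)-2,3-dihydro-1,4-dioxine | C[Si](C)(C)OC1=CO[C@@H](CCO[Si](C)(C)C(C)(C)C)[C@H](/C=C\OCc2ccc(OC)cc2)O1 | intermediate (not isolated)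
17 | trimethylsilyl (2S,3S,6S)-6-[2-(tert-butyldimethylsilyloxy)ethyl]-3-[(4-methoxybenzyl)oxy]-3,6-dihydro-2H-pyran-2-carboxylate | CC(C)(C)[Si](C)(C)OCC[C@@H]1O[C@H](C(=O)O[Si](C)(C)C)[C@@H](OCc2ccc(OC)cc2)C=C1 | intermediate (not isolated)
18 | (2S,3S,6S)-6-[2-(tert-butyldimethylsilyloxy)ethyl]-3-[(4-methoxybenzyl)oxy]-3,6-dihydro-2H-pyran-2-carboxylic acid | CC(C)(C)[Si](C)(C)OCC[C@@H]1O[C@H](C(=O)O)[C@@H](OCc2ccc(OC)cc2)C=C1 | intermediate (key-step product)
19 | [(2R,3S,6S)-6-[2-(tert-butyldimethylsilyloxy)ethyl]-3-[(4-methoxybenzyl)oxy]-3,6-dihydro-2H-pyran-2-yl]methanol | CC(C)(C)[Si](C)(C)OCC[C@@H]1O[C@H](CO)[C@@H](OCc2ccc(OC)cc2)C=C1 | intermediate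
20 | [(2R,3S,6S)-6-[2-(tert-butyldimethylsilyloxy)ethyl]-3-[(4-methoxybenzyl)oxy]-3,6-dihydro-2H-pyran-2-yl]methyl trifluoromethanesulfonate | CC(C)(C)[Si](C)(C)OCC[C@@H]1O[C@H](COS(=O)(=O)C(F)(F)F)[C@@H](OCc2ccc(OC)cc2)C=C1 | intermediate
21 | but-1-yne | CCC#C | starting material
22 | but-1-ynyllithium | CCC#C[Li] | intermediate (not isolated)
23 | (2R,3S,6S)-6-[2-(tert-butyldimethylsilyloxy)ethyl]-3-[(4-methoxybenzyl)oxy]-2-(pent-2-yn-1-yl)-3,6-dihydro-2H-pyran | CC(C)(C)[Si](C)(C)OCC[C@@H]1O[C@H](CC#CCC)[C@@H](OCc2ccc(OC)cc2)C=C1 | intermediate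
24 | chlorobis(cyclopentadienyl){(2E)-1-[(2R,3S,6S)-6-[2-(tert-butyldimethylsilyloxy)ethyl]-3-[(4-methoxybenzyl)oxy]-3,6-dihydro-2H-pyran-2-yl]pent-2-en-3-yl}zirconium | CC(C)(C)[Si](C)(C)OCC[C@@H]1O[C@H](C/C=C(/[Zr](Cl)(C2C=CC=C2)C2C=CC=C2)CC)[C@@H](OCc2ccc(OC)cc2)C=C1 | intermediate (not isolated)
25 | (2R,3S,6S)-2-[(2E)-3-bromopent-2-en-1-yl]-6-[2-(tert-butyldimethylsilyloxy)ethyl]-3-[(4-methoxybenzyl)oxy]-3,6-dihydro-2H-pyran | CC(C)(C)[Si](C)(C)OCC[C@@H]1O[C@H](C/C=C(/Br)CC)[C@@H](OCc2ccc(OC)cc2)C=C1 | intermediate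
26 | (2R,3S,6S)-2-[(2E)-3-bromopent-2-en-1-yl]-6-[2-(tert-butyldimethylsilyloxy)ethyl]-3,6-dihydro-2H-pyran-3-ol | CC(C)(C)[Si](C)(C)OCC[C@@H]1O[C@H](C/C=C(/Br)CC)[C@@H](O)C=C1 | intermediate
27 | {[(2R,3S,6S)-2-[(2E)-3-bromopent-2-en-1-yl]-6-[2-(tert-butyldimethylsilyloxy)ethyl]-3,6-dihydro-2H-pyran-3-yl]oxy}dimethylsilane | CC(C)(C)[Si](C)(C)OCC[C@@H]1O[C@H](C/C=C(/Br)CC)[C@@H](O[SiH](C)C)C=C1 | intermediate (not isolated)
28 | 4-[(2E)-3-bromopent-2-en-1-yl]-2-[2-(tert-butyldimethylsilyloxy)ethyl]-7,7-dimethyl-3,6-dioxa-7-silabicyclo[3.2.1]octane (both arms anti to the O–Si bridge, configuration as in 29) | CC(C)(C)[Si](C)(C)OCC[C@@H]1O[C@H](C/C=C(/Br)CC)[C@@H]2C[C@H]1[Si](C)(C)O2 | intermediate (not isolated)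
29 | (2R,3S,5R,6S)-2-[(2E)-3-bromopent-2-en-1-yl]-6-[2-(tert-butyldimethylsilyloxy)ethyl]oxane-3,5-diol | CC(C)(C)[Si](C)(C)OCC[C@@H]1O[C@H](C/C=C(/Br)CC)[C@@H](O)C[C@H]1O | intermediate
30 | (2R,3S,5R,6S)-2-[(2E)-3-bromopent-2-en-1-yl]-6-(2-hydroxyethyl)oxane-3,5-diol | OCC[C@@H]1O[C@H](C/C=C(/Br)CC)[C@@H](O)C[C@H]1O | intermediate
31 | (3aS,5R,6S,7aR)-5-[(2E)-3-bromopent-2-en-1-yl]hexahydro-2H-furo[3,2-b]pyran-2,6-diol (anomeric mixture) | OC1C[C@@H]2O[C@H](C/C=C(/Br)CC)[C@@H](O)C[C@H]2O1 | intermediate (not isolated)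
32 | (3aS,5R,6S,7aR)-5-[(2E)-3-bromopent-2-en-1-yl]-6-hydroxyhexahydro-2H-furo[3,2-b]pyran-2-one | O=C1C[C@@H]2O[C@H](C/C=C(/Br)CC)[C@@H](O)C[C@H]2O1 | intermediate
33 | (3aS,5R,6S,7aR)-5-[(2E)-3-bromopent-2-en-1-yl]-2-oxohexahydro-2H-furo[3,2-b]pyran-6-yl trifluoromethanesulfonate | O=C1C[C@@H]2O[C@H](C/C=C(/Br)CC)[C@@H](OS(=O)(=O)C(F)(F)F)C[C@H]2O1 | intermediate (not isolated)
34 | (3aS,5R,6R,7aR)-6-bromo-5-[(2E)-3-bromopent-2-en-1-yl]hexahydro-2H-furo[3,2-b]pyran-2-one | O=C1C[C@@H]2O[C@H](C/C=C(/Br)CC)[C@H](Br)C[C@H]2O1 | intermediate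
35 | (3aS,5R,6R,7aR)-6-bromo-5-[(2E)-3-bromopent-2-en-1-yl]hexahydro-2H-furo[3,2-b]pyran-2-ol (anomeric mixture) | OC1C[C@@H]2O[C@H](C/C=C(/Br)CC)[C@H](Br)C[C@H]2O1 | intermediate
36 | 1,3-bis(triisopropylsilyl)propyne | CC(C)[Si](C(C)C)(C(C)C)CC#C[Si](C(C)C)(C(C)C)C(C)C | starting material
37 | 1-lithio-1,3-bis(triisopropylsilyl)propyne | CC(C)[Si](C(C)C)(C(C)C)C([Li])C#C[Si](C(C)C)(C(C)C)C(C)C | intermediate (not isolated)
38 | (2S,3R,5R,6R)-5-bromo-6-[(2E)-3-bromopent-2-en-1-yl]-2-[(2Z)-5-(triisopropylsilyl)pent-2-en-4-yn-1-yl]oxan-3-ol | CC(C)[Si](C(C)C)(C(C)C)C#C/C=C\C[C@@H]1O[C@H](C/C=C(/Br)CC)[C@H](Br)C[C@H]1O | intermediate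
39 | (2S,3R,5R,6R)-5-bromo-6-[(2E)-3-bromopent-2-en-1-yl]-2-[(2Z)-5-(triisopropylsilyl)pent-2-en-4-yn-1-yl]oxan-3-yl trifluoromethanesulfonate | CC(C)[Si](C(C)C)(C(C)C)C#C/C=C\C[C@@H]1O[C@H](C/C=C(/Br)CC)[C@H](Br)C[C@H]1OS(=O)(=O)C(F)(F)F | intermediate (not isolated)
40 | triisopropyl{(3Z)-5-[(2S,3S,5R,6R)-5-bromo-6-[(2E)-3-bromopent-2-en-1-yl]-3-chlorooxan-2-yl]pent-3-en-1-yn-1-yl}silane | CC(C)[Si](C(C)C)(C(C)C)C#C/C=C\C[C@@H]1O[C@H](C/C=C(/Br)CC)[C@H](Br)C[C@@H]1Cl | intermediate
41 | (2R,3R,5S,6S)-3-bromo-2-[(2E)-3-bromopent-2-en-1-yl]-5-chloro-6-[(2Z)-pent-2-en-4-yn-1-yl]oxane | C#C/C=C\C[C@@H]1O[C@H](C/C=C(/Br)CC)[C@H](Br)C[C@@H]1Cl | target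

## Step count and least certain steps

Total: 21 steps. Longest linear sequence: 20 steps (5 → 41, steps 2–21); step 1 is a one-step branch that feeds step 6.

Step 8 (key step). The most likely failure is a slow rearrangement: in the enforced boat the Z alkoxy group and C6 crowd each other, so desilylation or decomposition of the ketene acetal may outrun C–C bond formation. The vinylogous acylal may also be lost on work-up. The fallback moves the C9 oxygen out of the rearrangement. It sets out from 10: chelation-controlled addition of CH2=CHMgBr/ZnBr2 with lactonisation should give (5S,6S)-5-[2-(tert-butyldimethylsilyloxy)ethyl]-6-ethenyl-1,4-dioxan-2-one F1, the parent substrate of this rearrangement class. Its Ireland–Claisen rearrangement gives (2S,6S)-6-[2-(tert-butyldimethylsilyloxy)ethyl]-3,6-dihydro-2H-pyran-2-carboxylic acid F2, and MeI/K2CO3 gives the methyl ester F3. Allylic hydroxylation with SeO2/t-BuOOH at C9, the only allylic methylene, should deliver oxygen anti to the C10 substituent through the ene/[2,3] sequence and give the hydroxy ester F4. 4-Methoxybenzyl trichloroacetimidate with catalytic acid gives the PMB ether ester F5, and LiAlH4 returns to the route at 19.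

Step 14. Closing the bridged siloxane requires both ring arms to turn axial. Intermolecular hydrosilylation, oligomerisation or simple recovery of the silyl ether may therefore win, and a platinum hydride may also isomerise the alkene. The fallback replaces directed delivery by conjugate addition. It sets out from 26: MnO2 gives the enone F6. Copper-catalysed conjugate borylation (CuCl, NaOt-Bu, a bisphosphine, B2pin2, MeOH) should add boron to C7 anti to the C6 arm to give the boryl ketone F7, and NaBO3 gives the hydroxy ketone F8. Axial hydride delivery (NaBH4, CeCl3, −78 °C) gives the equatorial C9 alcohol and returns to the route at 29.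

Step 12. Both alkyne substituents are primary, so regiocontrol may be poor and the C12 bromide may form alongside. Excess zirconium hydride may also add to the ring alkene and trigger β-alkoxide elimination. The fallback builds the bromoalkene by olefination. It sets out from 20: 2-lithio-1,3-dithiane gives the dithiane F9, and MeI/CaCO3 in aqueous MeCN gives the aldehyde F10. Horner–Wadsworth–Emmons reaction with (CF3CH2O)2P(O)CHBrCO2Et, t-BuOK and 18-crown-6 should give the (E)-α-bromoacrylate F11. i-Bu2AlH gives the allylic alcohol F12; MsCl/Et3N then LiBr gives the allylic bromide F13; Me2CuLi returns to the route at 25.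

Step 19. The lithium lactolate may open only slowly. The basic silylpropargyl anion would then attack the axial C9 bromide (E2), or the Peterson elimination may lose Z control. The fallback uses a less basic ylide and a cross-coupling. It sets out from 35: Ph3P=CHI (from Ph3PCH2I iodide and NaN(SiMe3)2, −78 °C → rt) should give the (Z)-vinyl iodide F14. Sonogashira coupling with (triisopropylsilyl)acetylene (Pd(PPh3)4, zerovalent palladium; CuI; i-Pr2NH) reacts at the iodide only and returns to the route at 38.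

Step 20. Chloride must approach C7 past the axial C9 bromine. Loss of the triflate by elimination, or ring contraction through participation of the ring oxygen, may therefore compete with substitution. The fallback reverses the order of the halogens. It sets out from 32: Et3SiOTf/2,6-lutidine gives the silyl ether lactone F15, and i-Bu2AlH gives the lactol F16. The Peterson olefination of step 19 gives the enyne alcohol F17. Tf2O then Bu4NCl gives the C7 chloride F18, now with no axial neighbour, and HF·pyridine gives the C9 alcohol F19. Tf2O then Bu4NBr, with the better nucleophile passing the smaller halogen, returns to the route at 40.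

## Further compounds

F1 | step 8 | (5S,6S)-5-[2-(tert-butyldimethylsilyloxy)ethyl]-6-ethenyl-1,4-dioxan-2-one | O=C1CO[C@@H](CCO[Si](C)(C)C(C)(C)C)[C@H](C=C)O1
F2 | step 8 | (2S,6S)-6-[2-(tert-butyldimethylsilyloxy)ethyl]-3,6-dihydro-2H-pyran-2-carboxylic acid | CC(C)(C)[Si](C)(C)OCC[C@@H]1O[C@H](C(=O)O)CC=C1
F3 | step 8 | methyl (2S,6S)-6-[2-(tert-butyldimethylsilyloxy)ethyl]-3,6-dihydro-2H-pyran-2-carboxylate | CC(C)(C)[Si](C)(C)OCC[C@@H]1O[C@H](C(=O)OC)CC=C1
F4 | step 8 | methyl (2S,3S,6S)-6-[2-(tert-butyldimethylsilyloxy)ethyl]-3-hydroxy-3,6-dihydro-2H-pyran-2-carboxylate | CC(C)(C)[Si](C)(C)OCC[C@@H]1O[C@H](C(=O)OC)[C@@H](O)C=C1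
F5 | step 8 | methyl (2S,3S,6S)-6-[2-(tert-butyldimethylsilyloxy)ethyl]-3-[(4-methoxybenzyl)oxy]-3,6-dihydro-2H-pyran-2-carboxylate | CC(C)(C)[Si](C)(C)OCC[C@@H]1O[C@H](C(=O)OC)[C@@H](OCc2ccc(OC)cc2)C=C1
F6 | step 14 | (2R,6S)-2-[(2E)-3-bromopent-2-en-1-yl]-6-[2-(tert-butyldimethylsilyloxy)ethyl]-2H-pyran-3(6H)-one | CC(C)(C)[Si](C)(C)OCC[C@@H]1O[C@H](C/C=C(/Br)CC)C(=O)C=C1
F7 | step 14 | (2R,5R,6S)-2-[(2E)-3-bromopent-2-en-1-yl]-6-[2-(tert-butyldimethylsilyloxy)ethyl]-5-(4,4,5,5-tetramethyl-1,3,2-dioxaborolan-2-yl)oxan-3-one (boron trans to the C6 arm) | CC(C)(C)[Si](C)(C)OCC[C@@H]1O[C@H](C/C=C(/Br)CC)C(=O)C[C@H]1B1OC(C)(C)C(C)(C)O1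
F8 | step 14 | (2R,5R,6S)-2-[(2E)-3-bromopent-2-en-1-yl]-6-[2-(tert-butyldimethylsilyloxy)ethyl]-5-hydroxyoxan-3-one | CC(C)(C)[Si](C)(C)OCC[C@@H]1O[C@H](C/C=C(/Br)CC)C(=O)C[C@H]1O
F9 | step 12 | 2-{[(2R,3S,6S)-6-[2-(tert-butyldimethylsilyloxy)ethyl]-3-[(4-methoxybenzyl)oxy]-3,6-dihydro-2H-pyran-2-yl]methyl}-1,3-dithiane | CC(C)(C)[Si](C)(C)OCC[C@@H]1O[C@H](CC2SCCCS2)[C@@H](OCc2ccc(OC)cc2)C=C1
F10 | step 12 | 2-[(2R,3S,6S)-6-[2-(tert-butyldimethylsilyloxy)ethyl]-3-[(4-methoxybenzyl)oxy]-3,6-dihydro-2H-pyran-2-yl]acetaldehyde | CC(C)(C)[Si](C)(C)OCC[C@@H]1O[C@H](CC=O)[C@@H](OCc2ccc(OC)cc2)C=C1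
F11 | step 12 | ethyl (2E)-2-bromo-4-[(2R,3S,6S)-6-[2-(tert-butyldimethylsilyloxy)ethyl]-3-[(4-methoxybenzyl)oxy]-3,6-dihydro-2H-pyran-2-yl]but-2-enoate | CC(C)(C)[Si](C)(C)OCC[C@@H]1O[C@H](C/C=C(/Br)C(=O)OCC)[C@@H](OCc2ccc(OC)cc2)C=C1
F12 | step 12 | (2E)-2-bromo-4-[(2R,3S,6S)-6-[2-(tert-butyldimethylsilyloxy)ethyl]-3-[(4-methoxybenzyl)oxy]-3,6-dihydro-2H-pyran-2-yl]but-2-en-1-ol | CC(C)(C)[Si](C)(C)OCC[C@@H]1O[C@H](C/C=C(/Br)CO)[C@@H](OCc2ccc(OC)cc2)C=C1
F13 | step 12 | (2R,3S,6S)-2-[(2E)-3,4-dibromobut-2-en-1-yl]-6-[2-(tert-butyldimethylsilyloxy)ethyl]-3-[(4-methoxybenzyl)oxy]-3,6-dihydro-2H-pyran | CC(C)(C)[Si](C)(C)OCC[C@@H]1O[C@H](C/C=C(/Br)CBr)[C@@H](OCc2ccc(OC)cc2)C=C1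
F14 | step 19 | (2S,3R,5R,6R)-5-bromo-6-[(2E)-3-bromopent-2-en-1-yl]-2-[(2Z)-3-iodoprop-2-en-1-yl]oxan-3-ol | I/C=C\C[C@@H]1O[C@H](C/C=C(/Br)CC)[C@H](Br)C[C@H]1O
F15 | step 20 | (3aS,5R,6S,7aR)-5-[(2E)-3-bromopent-2-en-1-yl]-6-(triethylsilyloxy)hexahydro-2H-furo[3,2-b]pyran-2-one | O=C1C[C@@H]2O[C@H](C/C=C(/Br)CC)[C@@H](O[Si](CC)(CC)CC)C[C@H]2O1
F16 | step 20 | (3aS,5R,6S,7aR)-5-[(2E)-3-bromopent-2-en-1-yl]-6-(triethylsilyloxy)hexahydro-2H-furo[3,2-b]pyran-2-ol (anomeric mixture) | OC1C[C@@H]2O[C@H](C/C=C(/Br)CC)[C@@H](O[Si](CC)(CC)CC)C[C@H]2O1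
F17 | step 20 | (2S,3R,5S,6R)-6-[(2E)-3-bromopent-2-en-1-yl]-5-(triethylsilyloxy)-2-[(2Z)-5-(triisopropylsilyl)pent-2-en-4-yn-1-yl]oxan-3-ol | CC(C)[Si](C(C)C)(C(C)C)C#C/C=C\C[C@@H]1O[C@H](C/C=C(/Br)CC)[C@@H](O[Si](CC)(CC)CC)C[C@H]1O
F18 | step 20 | {(3Z)-5-[(2S,3S,5S,6R)-6-[(2E)-3-bromopent-2-en-1-yl]-3-chloro-5-(triethylsilyloxy)oxan-2-yl]pent-3-en-1-yn-1-yl}triisopropylsilane | CC(C)[Si](C(C)C)(C(C)C)C#C/C=C\C[C@@H]1O[C@H](C/C=C(/Br)CC)[C@@H](O[Si](CC)(CC)CC)C[C@@H]1Cl
F19 | step 20 | (2R,3S,5S,6S)-2-[(2E)-3-bromopent-2-en-1-yl]-5-chloro-6-[(2Z)-5-(triisopropylsilyl)pent-2-en-4-yn-1-yl]oxan-3-ol | CC(C)[Si](C(C)C)(C(C)C)C#C/C=C\C[C@@H]1O[C@H](C/C=C(/Br)CC)[C@@H](O)C[C@@H]1Cl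
A1 | alternative 1 | 6-acetoxy-2H-pyran-3(6H)-one | CC(=O)OC1OCC(=O)C=C1
A2 | alternative 1 | 2,2-dimethyl-1,3-dioxole | CC1(C)OC=CO1
A3 | alternative 1 | 6,7-exo-O-isopropylidene-8-oxabicyclo[3.2.1]oct-3-en-2-one | O=C1C=C[C@@H]2O[C@H]1[C@H]3OC(C)(C)O[C@@H]23
A4 | alternative 2 | 2-deoxy-D-ribose | O=CC[C@H](O)[C@H](O)CO
A5 | alternative 2 | ethyl (2E)-3-{[(3S,4R)-3-(tert-butyldimethylsilyloxy)-1-oxonon-6-yn-4-yl]oxy}prop-2-enoate | CCOC(=O)/C=C/O[C@H](CC#CCC)[C@@H](O[Si](C)(C)C(C)(C)C)CC=O
A6 | alternative 2 | samarium diiodide | [Sm+2].[I-].[I-]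
A7 | alternative 2 | ethyl 2-[(2S,3R,5S,6R)-5-(tert-butyldimethylsilyloxy)-3-hydroxy-6-(pent-2-yn-1-yl)oxan-2-yl]acetate | CCOC(=O)C[C@@H]1O[C@H](CC#CCC)[C@@H](O[Si](C)(C)C(C)(C)C)C[C@H]1O
A8 | alternative 3 | (1S)-3-(tert-butyldimethylsilyloxy)-1-[5-(pent-2-yn-1-yl)furan-2-yl]propan-1-ol | CCC#CCc1ccc(o1)[C@@H](O)CCO[Si](C)(C)C(C)(C)C
A9 | alternative 3 | N-bromosuccinimide | O=C1CCC(=O)N1Br
A10 | alternative 3 | (2S)-2-[2-(tert-butyldimethylsilyloxy)ethyl]-6-hydroxy-6-(pent-2-yn-1-yl)-2H-pyran-3(6H)-one (anomeric mixture) | O=C1C=CC(O)(CC#CCC)O[C@H]1CCO[Si](C)(C)C(C)(C)C
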